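## Retrosynthetic overview

1. The veratroyl ester is installed last, by primary-selective O-acylation of the all-cis diol.
2. The diol comes from LiAlH4 reduction of an all-cis 4-acetoxy-oxolane-3-carboxylate, which removes the acetate and reduces the ethyl ester together.
3. Key disconnection: all three stereocentres are set in one enantioselective, all-syn hydrogenation of an aromatic 2-aryl-3-ester-4-acetoxyfuran.
4. That furan is made in one pot: veratroyl chloride C-acylates ethyl 4-chloroacetoacetate, chloride displacement closes the furan-3(2H)-one, and O-acetylation aromatises it.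
5. Ring order: the furan (later oxolane) ring is the only ring formed; both arene rings are bought in as veratroyl chloride.

## Assumptions

- Ring locants used below: O1, C2 (aryl), C3 (CO2Et or CH2O), C4 (O), C5. The target is the 2,3,4-all-cis isomer, (2S,3R,4S).
- The sense of induction of the new hydrogenation cannot be predicted. The route is written for the ligand enantiomer that gives (2S,3S,4S)-7; the first run shows which this is.

## Route

Step 1
Reactants: 1 3,4-dimethoxybenzoyl chloride; 2 ethyl 4-chloro-3-oxobutanoate
Product: 5 ethyl 4-acetoxy-2-(3,4-dimethoxyphenyl)furan-3-carboxylate, via chloro triketo ester 3 (not isolated), via furan-3(2H)-one ester 4 (not isolated)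
Conditions: MgCl2 (1.2 equiv), i-Pr2NEt (4 equiv), MeCN, 0 °C → rt, then 60 °C; then Ac2O (1.5 equiv), DMAP (5 mol%), 0 °C → rt
Reagents that add atoms: acetic anhydride, CC(=O)OC(C)=O
Why: Mg-chelate-controlled C-acylation of the β-keto ester (Claisen-type acylation) gives 3, whose aryl-ketone enolate oxygen displaces the γ-chloride in a 5-exo-tet intramolecular O-alkylation (the classical route to 4-alkoxycarbonyl-furan-3(2H)-ones) to give 4, and O-acetylation of the enolate of 4 is driven by aromatisation to the furan; no stereocentre is formed.

Step 2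
Reactants: 5 ethyl 4-acetoxy-2-(3,4-dimethoxyphenyl)furan-3-carboxylate
Product: 7 ethyl (2S,3S,4S)-4-acetoxy-2-(3,4-dimethoxyphenyl)oxolane-3-carboxylate (all-cis), via (4S)-4-acetoxy-4,5-dihydrofuran ester 6 (not isolated)
Conditions: [Ru(cod)(2-methylallyl)2] (5 mol%), SINpEt·HBF4 (10 mol%, enantiomer selected for the required 4S configuration), KOt-Bu (10 mol%), preformed in n-hexane at 70 °C; then 5 in toluene, H2 (100 bar), 40 °C, 24 h
Reagents that add atoms: none
Why: Proposed new method: the chiral Ru(II)–bis-NHC catalyst should add H2 enantioface-selectively to the least hindered C4=C5 enol-acetate bond of the furan (setting C4 as S, giving 6) and then reduce the remaining tetrasubstituted C2=C3 vinylogous-carbonate bond syn from the same face, anti to the new OAc group, so that the new hydrogens at C2, C3 and C4 lie on one face and aryl, CO2Et and OAc are all cis (C2 S, C3 S); the closest known reaction types are the Ru–SINpEt-catalysed enantioselective hydrogenation of 2-aryl and 2,4-/2,5-disubstituted furans to cis-oxolanes, the same catalyst's reduction of β-aryl-β-alkoxy enones (flavones, chromones), and the asymmetric hydrogenation of enol acetates and of trisubstituted pyrrole esters to all-cis products.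

Step 3
Reactants: 7 ethyl (2S,3S,4S)-4-acetoxy-2-(3,4-dimethoxyphenyl)oxolane-3-carboxylate
Product: 8 (3S,4R,5S)-5-(3,4-dimethoxyphenyl)-4-(hydroxymethyl)oxolan-3-ol
Conditions: LiAlH4 (2.5 equiv), THF, −40 → 0 °C; Fieser work-up (H2O, 15% NaOH, H2O)
Reagents that add atoms: none
Why: Hydride reduction of the ethyl ester to the primary alcohol with simultaneous reductive cleavage of the acetate (ester reduction) breaks no bond at C2–C4, and the low temperature lets carbonyl attack outrun β-elimination of acetate or epimerisation at C3, so the all-cis arrangement is kept (the C3 descriptor changes from S to R only through CIP priorities).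

Step 4
Reactants: 8 (3S,4R,5S)-5-(3,4-dimethoxyphenyl)-4-(hydroxymethyl)oxolan-3-ol; 1 3,4-dimethoxybenzoyl chloride
Product: 9 [(2S,3R,4S)-2-(3,4-dimethoxyphenyl)-4-hydroxyoxolan-3-yl]methyl 3,4-dimethoxybenzoate
Conditions: 1 (1.05 equiv), 2,4,6-collidine (3 equiv), CH2Cl2, −40 → 0 °C
Reagents that add atoms: none
Why: Kinetically controlled nucleophilic acyl substitution (O-acylation with an acid chloride) takes place at the unhindered primary hydroxyl far faster than at the ring hydroxyl flanked by two cis substituents, and the primary ester is also the thermodynamically preferred monoester, so no stereocentre is touched.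

## Compound list

1 | 3,4-dimethoxybenzoyl chloride (veratroyl chloride) | COc1ccc(cc1OC)C(Cl)=O | starting material
2 | ethyl 4-chloro-3-oxobutanoate | CCOC(=O)CC(=O)CCl | starting material
3 | ethyl 4-chloro-2-(3,4-dimethoxybenzoyl)-3-oxobutanoate | CCOC(=O)C(C(=O)CCl)C(=O)c1ccc(OC)c(OC)c1 | intermediate (not isolated)
4 | ethyl 2-(3,4-dimethoxyphenyl)-4-oxo-4,5-dihydrofuran-3-carboxylate | CCOC(=O)C1=C(OCC1=O)c1ccc(OC)c(OC)c1 | intermediate (not isolated)
5 | ethyl 4-acetoxy-2-(3,4-dimethoxyphenyl)furan-3-carboxylate | CCOC(=O)c1c(OC(C)=O)coc1-c1ccc(OC)c(OC)c1 | intermediate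
6 | ethyl (4S)-4-acetoxy-2-(3,4-dimethoxyphenyl)-4,5-dihydrofuran-3-carboxylate | CCOC(=O)C1=C(c2ccc(OC)c(OC)c2)OC[C@H]1OC(C)=O | intermediate (not isolated)
7 | ethyl (2S,3S,4S)-4-acetoxy-2-(3,4-dimethoxyphenyl)oxolane-3-carboxylate (all-cis) | CCOC(=O)[C@@H]1[C@H](OC(C)=O)CO[C@@H]1c1ccc(OC)c(OC)c1 | intermediate
8 | (3S,4R,5S)-5-(3,4-dimethoxyphenyl)-4-(hydroxymethyl)oxolan-3-ol (all-cis) | OC[C@@H]1[C@H](O)CO[C@@H]1c1ccc(OC)c(OC)c1 | intermediate
9 | [(2S,3R,4S)-2-(3,4-dimethoxyphenyl)-4-hydroxyoxolan-3-yl]methyl 3,4-dimethoxybenzoate | COc1ccc(C(=O)OC[C@@H]2[C@H](O)CO[C@@H]2c2ccc(OC)c(OC)c2)cc1OC | target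

## Step count and risks

Total step count: 4. Longest linear sequence: 4 steps (1 + 2 → 5 → 7 → 8 → 9).

**Step 2 (most likely to fail).** A 2,3,4-trisubstituted 3-acyloxyfuran has no precedent in asymmetric hydrogenation. The reduction may stall at 6, lose acetic acid from 6 to give the 4-deoxy furan, epimerise C3 of 7 through residual base, or give low ee. The ee can be raised by crystallising 8. The fallback replaces the catalyst-controlled furan reduction by a reagent-controlled ketone reduction followed by a substrate-controlled alkene hydrogenation. It sets out from 4, isolated by stopping step 1 before the acetic anhydride is added. Corey–Bakshi–Shibata reduction of the ring ketone ((S)-Me-CBS 20 mol%, BH3·SMe2, THF, −20 °C) gives the allylic alcohol ethyl (4S)-2-(3,4-dimethoxyphenyl)-4-hydroxy-4,5-dihydrofuran-3-carboxylate F1; with the tetrasubstituted alkenyl side as the large group, the usual model predicts 4S. Acetylation (Ac2O, pyridine, DMAP) gives 6, now isolated. Heterogeneous hydrogenation (H2 50 bar, Rh/Al2O3, EtOAc) adds to the push–pull alkene from the face anti to the acetate, and the fallback comes back to the route at 7.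

**Step 1.** Three events share one flask. Possible failures are O-aroylation of the magnesium enolate, self-alkylation of 2, ring closure through the ester oxygen (the 2-ethoxy-3-aroyl isomer), or C-acetylation of 4. The fallback reverses the order of the two acylations and isolates the furanone. It sets out from 1. Decarboxylative acylation of potassium ethyl malonate (MgCl2, Et3N, MeCN) gives the acyl malonate half-ester 2-(3,4-dimethoxybenzoyl)-3-ethoxy-3-oxopropanoic acid F2, which loses CO2 on acidic work-up to give ethyl 3-(3,4-dimethoxyphenyl)-3-oxopropanoate F3. The magnesium chelate of F3 (MgCl2, pyridine, CH2Cl2, 0 °C) is C-acylated with chloroacetyl chloride to 3, which is closed with Et3N to 4. Compound 4 is crystallised and acetylated separately (Ac2O, Et3N, DMAP), and the fallback comes back to the route at 5.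

**Step 4.** Diacylation, or O→O acyl migration during work-up, could give mixtures of mono- and diesters. The fallback replaces kinetic selectivity by tin-templated activation of the primary oxygen. It sets out from 8. Bu2SnO (toluene, reflux, Dean–Stark) gives the six-membered dibutylstannylene acetal of diol 8 F4. F4 reacts with 1 (1.0 equiv, CH2Cl2, 0 °C) at the primary oxygen only, and aqueous work-up releases the ring hydroxyl, so the fallback comes back to the route at 9.

## Further compounds

F1 | step 2 | ethyl (4S)-2-(3,4-dimethoxyphenyl)-4-hydroxy-4,5-dihydrofuran-3-carboxylate | CCOC(=O)C1=C(c2ccc(OC)c(OC)c2)OC[C@H]1O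
F2 | step 1 | 2-(3,4-dimethoxybenzoyl)-3-ethoxy-3-oxopropanoic acid | CCOC(=O)C(C(O)=O)C(=O)c1ccc(OC)c(OC)c1
F3 | step 1 | ethyl 3-(3,4-dimethoxyphenyl)-3-oxopropanoate | CCOC(=O)CC(=O)c1ccc(OC)c(OC)c1
F4 | step 4 | dibutylstannylene acetal of diol 8 | CCCC[Sn]1(CCCC)OC[C@@H]2[C@H](O1)CO[C@@H]2c1ccc(OC)c(OC)c1
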